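**Retrosynthetic overview** (cembrane numbering: C1 carries isopropyl, C3–C4 is the oxirane, C7=C8 is the Z-enone olefin with C19H2OH on C8, C9 and C14 are the ketones, C12 carries Me, C13 carries OH)
1. The 14-membered carbocycle is closed last, at C6–C7, by a one-pot 9-BBN hydroboration / B-alkyl Suzuki–Miyaura macrocyclisation of an acyclic vinyl-oxirane / (Z)-vinyl iodide. The oxirane is the first ring made (step 2) and is carried through.
2. Enabling feature: C6 lies two carbons from the fully substituted oxirane carbon C4, so the C5=C6 vinyl group has no allylic hydrogen and should take boron only at C6. C7 is the β-carbon of the unit C7=C8(C19H2OH)–C9=O, the retron of an iodide-triggered allenolate/formaldehyde aldol that gives the Z-iodide, and stereoretentive coupling then fixes the Z-olefin.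
3. In the same flask 9-BBN also masks the C9 alcohol and the C14 enone, so only a double oxidation and a desilylation follow ring closure.
4. C1=C2 comes from a Horner–Wadsworth–Emmons union of a C1/C14–C7 ketophosphonate with the C2–C6 epoxy aldehyde.
5. C12 comes from (R)-citronellic acid, C13 from an auxiliary-controlled enolate hydroxylation, and C3/C4 from Sharpless epoxidation of a Z-dienol.

Key step: step 16

Remark: the carbinol centres at C9 (from step 9 on) and C14 (step 16) and the phosphonate-bearing C1 (step 14) should form as epimer mixtures. They are drawn without configuration because oxidation or olefination erases them.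

Step 1
Reactants: 1 (2Z)-3-methylpent-2-en-4-yn-1-ol
Product: 2 (2Z)-3-methylpenta-2,4-dien-1-ol
Conditions: H2 (1 atm), Pd/CaCO3 poisoned with Pb(OAc)2, quinoline, Et2O, 0 °C, stopped after 1 equiv H2
Reagents that add atoms: none
Why: Lindlar semihydrogenation should stop at the terminal alkene and leave the Z-trisubstituted olefin unchanged.

Step 2
Reactants: 2 (2Z)-3-methylpenta-2,4-dien-1-ol
Product: 3 [(2S,3R)-3-ethenyl-3-methyloxiran-2-yl]methanol
Conditions: Ti(OiPr)4 (10 mol %), L-(+)-diethyl tartrate (13 mol %), t-BuOOH (decane), 4 Å MS, CH2Cl2, −20 °C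
Reagents that add atoms: tert-butyl hydroperoxide, CC(C)(C)OO
Why: Sharpless asymmetric epoxidation oxidises only the allylic-alcohol olefin; the L-(+)-tartrate complex should give the (2S,3R) epoxide as it does with nerol, and syn addition to the Z-olefin sets the cis relation of the two carbon chains at C3 and C4.

Step 3
Reactants: 3 [(2S,3R)-3-ethenyl-3-methyloxiran-2-yl]methanol
Product: 4 (2R,3R)-3-ethenyl-3-methyloxirane-2-carbaldehyde
Conditions: Dess–Martin periodinane, NaHCO3, CH2Cl2, 0 °C; used at once as a cold solution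
Reagents that add atoms: none
Why: Buffered Dess–Martin oxidation should give the non-enolisable epoxy aldehyde without touching oxirane or vinyl group, and cold handling avoids sigmatropic rearrangement of the cis-formyl/vinyl oxirane.

Step 4
Reactants: 5 (3R)-3,7-dimethyloct-6-enoic acid, (R)-citronellic acid
Product: 6 (4S)-4-benzyl-3-[(3R)-3,7-dimethyloct-6-enoyl]-1,3-oxazolidin-2-one
Conditions: (S)-4-benzyl-1,3-oxazolidin-2-one, DCC, DMAP (cat.), CH2Cl2, 0 °C to rt
Reagents that add atoms: (S)-4-benzyl-1,3-oxazolidin-2-one, O=C1N[C@@H](Cc2ccccc2)CO1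
Why: Steglich-type carbodiimide N-acylation attaches the chiral oxazolidinone without affecting the C12 stereocentre.

Step 5
Reactants: 6 (4S)-4-benzyl-3-[(3R)-3,7-dimethyloct-6-enoyl]-1,3-oxazolidin-2-one
Product: 8 (4S)-4-benzyl-3-[(2S,3R)-2-hydroxy-3,7-dimethyloct-6-enoyl]-1,3-oxazolidin-2-one, via sodium enolate 7 (not isolated)
Conditions: NaN(SiMe3)2, THF, −78 °C; 3-phenyl-2-(phenylsulfonyl)oxaziridine, −78 °C; AcOH
Reagents that add atoms: sodium bis(trimethylsilyl)amide, C[Si](C)(C)[N-][Si](C)(C)C.[Na+] (sodium stays only in 7); 3-phenyl-2-(phenylsulfonyl)oxaziridine, O=S(=O)(c1ccccc1)N1OC1c1ccccc1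
Why: In this auxiliary-controlled enolate hydroxylation with an N-sulfonyloxaziridine, the chelated Z-enolate is attacked on the face opposite the benzyl group, which should set the (S)-carbinol C13.

Step 6
Reactants: 8 (4S)-4-benzyl-3-[(2S,3R)-2-hydroxy-3,7-dimethyloct-6-enoyl]-1,3-oxazolidin-2-one
Product: 9 methyl (2S,3R)-2-hydroxy-3,7-dimethyloct-6-enoate
Conditions: Mg(OMe)2 (0.3 equiv), MeOH, 0 °C
Reagents that add atoms: methanol, CO
Why: Magnesium-alkoxide transesterification cleaves the exocyclic imide carbonyl and should release the α-hydroxy ester without epimerisation.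

Step 7
Reactants: 9 methyl (2S,3R)-2-hydroxy-3,7-dimethyloct-6-enoate
Product: 10 methyl (2S,3R)-2-(tert-butyldimethylsilyloxy)-3,7-dimethyloct-6-enoate
Conditions: TBSOTf, 2,6-lutidine, CH2Cl2, 0 °C
Reagents that add atoms: tert-butyldimethylsilyl triflate, CC(C)(C)[Si](C)(C)OS(=O)(=O)C(F)(F)F
Why: Silyl triflate silylation protects the hindered secondary alcohol until the last step.

Step 8
Reactants: 10 methyl (2S,3R)-2-(tert-butyldimethylsilyloxy)-3,7-dimethyloct-6-enoate
Product: 12 methyl (2S,3R)-2-(tert-butyldimethylsilyloxy)-3-methyl-6-oxohexanoate, via secondary ozonide 11 (not isolated)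
Conditions: O3, CH2Cl2, −78 °C; Me2S, −78 °C to rt
Reagents that add atoms: ozone, [O-][O+]=O
Why: Ozonolysis with reductive work-up cleaves the only olefin and unveils C9 as an aldehyde.

Step 9
Reactants: 12 methyl (2S,3R)-2-(tert-butyldimethylsilyloxy)-3-methyl-6-oxohexanoate
Product: 13 methyl (2S,3R)-2-(tert-butyldimethylsilyloxy)-6-hydroxy-3-methyloct-7-ynoate (C6 epimers)
Conditions: HC≡CMgBr (1.2 equiv), THF, −78 °C; H2O
Reagents that add atoms: ethynylmagnesium bromide, C#C[Mg]Br
Why: Grignard addition at low temperature should take the aldehyde in preference to the hindered α-silyloxy ester and brings in C8 and C7.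

Step 10
Reactants: 13 methyl (2S,3R)-2-(tert-butyldimethylsilyloxy)-6-hydroxy-3-methyloct-7-ynoate
Product: 14 methyl (2S,3R)-2-(tert-butyldimethylsilyloxy)-3-methyl-6-oxooct-7-ynoate
Conditions: Dess–Martin periodinane, NaHCO3, CH2Cl2, 0 °C
Reagents that add atoms: none
Why: Dess–Martin oxidation of the propargylic alcohol gives the terminal ynone under neutral conditions.

Step 11
Reactants: 14 methyl (2S,3R)-2-(tert-butyldimethylsilyloxy)-3-methyl-6-oxooct-7-ynoate
Product: 16 methyl (2S,3R,7Z)-2-(tert-butyldimethylsilyloxy)-7-(hydroxymethyl)-8-iodo-3-methyl-6-oxooct-7-enoate, via magnesium iodoallenolate 15 (not isolated)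
Conditions: MgI2 (1.5 equiv), CH2O (monomer, cracked from paraformaldehyde, excess), CH2Cl2, −20 to 0 °C; H2O
Reagents that add atoms: magnesium iodide, [Mg+2].[I-].[I-]; formaldehyde, C=O
Why: In this iodide-triggered Morita–Baylis–Hillman-type three-component reaction iodide adds 1,4 to the ynone and formaldehyde meets the allenolate from the side of hydrogen, so the kinetic product should be the Z-β-iodo enone with iodine cis to the ketone.

Step 12
Reactants: 16 methyl (2S,3R,7Z)-2-(tert-butyldimethylsilyloxy)-7-(hydroxymethyl)-8-iodo-3-methyl-6-oxooct-7-enoate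
Product: 17 methyl (2S,3R,7Z)-2-(tert-butyldimethylsilyloxy)-7-[(tert-butyldimethylsilyloxy)methyl]-8-iodo-3-methyl-6-oxooct-7-enoate
Conditions: TBSOTf, 2,6-lutidine, CH2Cl2, −78 °C
Reagents that add atoms: tert-butyldimethylsilyl triflate, CC(C)(C)[Si](C)(C)OS(=O)(=O)C(F)(F)F
Why: Silylation with a non-nucleophilic base protects C19-OH and avoids addition–elimination at the β-iodo enone.

Step 13
Reactants: 17 methyl (2S,3R,7Z)-2-(tert-butyldimethylsilyloxy)-7-[(tert-butyldimethylsilyloxy)methyl]-8-iodo-3-methyl-6-oxooct-7-enoate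
Product: 18 methyl (2S,3R,7Z)-2-(tert-butyldimethylsilyloxy)-7-[(tert-butyldimethylsilyloxy)methyl]-6-hydroxy-8-iodo-3-methyloct-7-enoate (C6 epimers)
Conditions: NaBH4, CeCl3·7H2O, MeOH, −78 °C
Reagents that add atoms: none
Why: Luche 1,2-reduction removes the Michael-acceptor character of the iodo enone before carbanion chemistry, and keeps the ester, the C–I bond and the olefin geometry.

Step 14
Reactants: 18 methyl (2S,3R,7Z)-2-(tert-butyldimethylsilyloxy)-7-[(tert-butyldimethylsilyloxy)methyl]-6-hydroxy-8-iodo-3-methyloct-7-enoate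
Product: 19 β-ketophosphonate in which the CO2Me of 18 has become C(=O)CH(iPr)P(O)(OEt)2 (12R,13S,7Z; C1 and C9 epimer mixtures)
Conditions: diethyl (2-methylpropyl)phosphonate (4 equiv), n-BuLi (3.9 equiv), THF, −78 °C; then 18, −78 °C; H2O
Reagents that add atoms: diethyl (2-methylpropyl)phosphonate, CC(C)CP(=O)(OCC)OCC
Why: Acylation of an α-lithio phosphonate by an ester stops at the ketone stage because the product is deprotonated, one equivalent being consumed by the free alcohol, and it brings in C1 with the isopropyl group.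

Step 15
Reactants: 19 β-ketophosphonate; 4 (2R,3R)-3-ethenyl-3-methyloxirane-2-carbaldehyde
Product: 20 acyclic (1E,3S,4R,7Z,12R,13S) precursor: C14 enone joined at C2 to the 4-vinyl-4-methyl oxirane, C7 iodide, free C9-OH, C13- and C19-OTBS
Conditions: Ba(OH)2·8H2O (activated), THF/H2O 40:1, 0 °C to rt; kept below 30 °C
Reagents that add atoms: none
Why: Horner–Wadsworth–Emmons olefination under mild hydroxide activation tolerates the free alcohol, vinyl iodide and epoxy aldehyde, and should place the oxirane residue trans to the bulky acyl group (E).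

Step 16
Reactants: 20 acyclic (1E,3S,4R,7Z,12R,13S) precursor
Product: 22 (1E,3S,4R,7Z,12R,13S)-13,19-bis(tert-butyldimethylsilyloxy)-3,4-epoxycembra-1,7-diene-9,14-diol (C9 and C14 epimers), via tris-boryl adduct 21 (not isolated)
Conditions: 9-BBN (4.5 equiv, 0.5 M in THF), 0 °C to rt, 5 h; then slow addition (12 h) to Pd(dppf)Cl2 (20 mol %), AsPh3 (40 mol %), Cs2CO3 (6 equiv), DMF/THF/H2O, final 1 mM, rt to 40 °C
Reagents that add atoms: 9-borabicyclo[3.3.1]nonane, B1C2CCCC1CCC2 (boron stays only in 21)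
Why: 9-BBN should first turn the C9 alcohol into a borinate and reduce the C14 enone 1,2 to the allylic borinate (a known selective enone reduction that spares oxiranes and vinyl iodides), and then hydroborate the only monosubstituted olefin with boron at C6, because C4 is fully substituted. In the palladium flask zerovalent palladium inserts into the C7–I bond with retention, the hydroxyborate transfers the primary alkyl group, and reductive elimination forms C6–C7. The closest known reaction type is the hydroboration/B-alkyl Suzuki–Miyaura macrocyclisation of ω-alkenyl vinyl iodides used for carbocycles and macrolides of 12 to 20 members. The single ring closed is the 14-membered carbocycle, formed end-to-end by reductive elimination from a 15-membered palladacycle, with pseudo-high dilution disfavouring dimers. No lasting stereocentre is created: the Z-olefin is inherited from the iodide, and the C14 carbinol, like C9, is an epimer mixture that step 17 erases (any unreduced enone converges there as well). The step needs C–I insertion to precede ionisation of the remaining alkenyl oxirane and transmetallation to precede 1,3-elimination of the γ-boryl oxirane, which the very reactive iodide, the crowded trisubstituted C1=C2 olefin, the tertiary oxirane carbon and arsine-accelerated coupling near room temperature should secure.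

Step 17
Reactants: 22 (1E,3S,4R,7Z,12R,13S)-13,19-bis(tert-butyldimethylsilyloxy)-3,4-epoxycembra-1,7-diene-9,14-diol
Product: 23 (1E,3S,4R,7Z,12R,13S)-13,19-bis(tert-butyldimethylsilyloxy)-3,4-epoxycembra-1,7-diene-9,14-dione
Conditions: Dess–Martin periodinane (3 equiv), NaHCO3, CH2Cl2, 0 °C
Reagents that add atoms: none
Why: Buffered Dess–Martin oxidation converts both allylic alcohols into the enones in one operation, without base or nucleophile that could isomerise the Z-enone.

Step 18
Reactants: 23 (1E,3S,4R,7Z,12R,13S)-13,19-bis(tert-butyldimethylsilyloxy)-3,4-epoxycembra-1,7-diene-9,14-dione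
Product: 24 (1E,3S,4R,7Z,12R,13S)-3,4-epoxy-13,19-dihydroxycembra-1,7-diene-9,14-dione (target)
Conditions: HF·pyridine, pyridine, THF, 0 °C to rt
Reagents that add atoms: none
Why: Pyridine-buffered fluoride desilylation removes both silyl ethers under conditions that trisubstituted oxiranes and α-hydroxy ketones normally survive.

**Compound list**
1 | (2Z)-3-methylpent-2-en-4-yn-1-ol | OC/C=C(/C)C#C | starting material
2 | (2Z)-3-methylpenta-2,4-dien-1-ol | OC/C=C(/C)C=C | intermediate
3 | [(2S,3R)-3-ethenyl-3-methyloxiran-2-yl]methanol | OC[C@@H]1O[C@]1(C)C=C | intermediate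
4 | (2R,3R)-3-ethenyl-3-methyloxirane-2-carbaldehyde | O=C[C@@H]1O[C@]1(C)C=C | intermediate
5 | (R)-citronellic acid | CC(C)=CCC[C@@H](C)CC(=O)O | starting material
6 | N-citronelloyl (S)-4-benzyloxazolidinone | CC(C)=CCC[C@@H](C)CC(=O)N1[C@@H](Cc2ccccc2)COC1=O | intermediate
7 | sodium Z-enolate of 6 | CC(C)=CCC[C@@H](C)/C=C(\[O-])N1[C@@H](Cc2ccccc2)COC1=O.[Na+] | intermediate
8 | (2S,3R)-2-hydroxy imide | CC(C)=CCC[C@@H](C)[C@H](O)C(=O)N1[C@@H](Cc2ccccc2)COC1=O | intermediate
9 | methyl (2S,3R)-2-hydroxy-3,7-dimethyloct-6-enoate | CC(C)=CCC[C@@H](C)[C@H](O)C(=O)OC | intermediate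
10 | TBS ether of 9 | CC(C)=CCC[C@@H](C)[C@H](O[Si](C)(C)C(C)(C)C)C(=O)OC | intermediate
11 | secondary ozonide of 10 | CC1(C)OOC(CC[C@@H](C)[C@H](O[Si](C)(C)C(C)(C)C)C(=O)OC)O1 | intermediate
12 | C9 aldehyde | O=CCC[C@@H](C)[C@H](O[Si](C)(C)C(C)(C)C)C(=O)OC | intermediate
13 | propargylic alcohol | C#CC(O)CC[C@@H](C)[C@H](O[Si](C)(C)C(C)(C)C)C(=O)OC | intermediate
14 | terminal ynone | C#CC(=O)CC[C@@H](C)[C@H](O[Si](C)(C)C(C)(C)C)C(=O)OC | intermediate
15 | magnesium β-iodoallenolate | IC=C=C(O[Mg]I)CC[C@@H](C)[C@H](O[Si](C)(C)C(C)(C)C)C(=O)OC | intermediate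
16 | (Z)-β-iodo-α-(hydroxymethyl) enone | I/C=C(/CO)C(=O)CC[C@@H](C)[C@H](O[Si](C)(C)C(C)(C)C)C(=O)OC | intermediate
17 | C19 TBS ether of 16 | I/C=C(/CO[Si](C)(C)C(C)(C)C)C(=O)CC[C@@H](C)[C@H](O[Si](C)(C)C(C)(C)C)C(=O)OC | intermediate
18 | (Z)-iodo allylic alcohol | I/C=C(/CO[Si](C)(C)C(C)(C)C)C(O)CC[C@@H](C)[C@H](O[Si](C)(C)C(C)(C)C)C(=O)OC | intermediate
19 | α-isopropyl β-ketophosphonate | I/C=C(/CO[Si](C)(C)C(C)(C)C)C(O)CC[C@@H](C)[C@H](O[Si](C)(C)C(C)(C)C)C(=O)C(C(C)C)P(=O)(OCC)OCC | intermediate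
20 | acyclic vinyl-oxirane / vinyl iodide precursor | I/C=C(/CO[Si](C)(C)C(C)(C)C)C(O)CC[C@@H](C)[C@H](O[Si](C)(C)C(C)(C)C)C(=O)/C(C(C)C)=C/[C@@H]1O[C@]1(C)C=C | intermediate
21 | tris(9-BBN) adduct (C6–B, C9–O–B, C14–O–B) | I/C=C(/CO[Si](C)(C)C(C)(C)C)C(OB2C3CCCC2CCC3)CC[C@@H](C)[C@H](O[Si](C)(C)C(C)(C)C)C(OB2C3CCCC2CCC3)/C(C(C)C)=C/[C@@H]1O[C@]1(C)CCB2C3CCCC2CCC3 | intermediate
22 | macrocyclic 9,14-diol | CC(C)/C1=C\[C@@H]2O[C@]2(C)CC/C=C(/CO[Si](C)(C)C(C)(C)C)C(O)CC[C@@H](C)[C@H](O[Si](C)(C)C(C)(C)C)C1O | intermediate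
23 | macrocyclic 9,14-dione bis-TBS ether | CC(C)/C1=C\[C@@H]2O[C@]2(C)CC/C=C(/CO[Si](C)(C)C(C)(C)C)C(=O)CC[C@@H](C)[C@H](O[Si](C)(C)C(C)(C)C)C1=O | intermediate
24 | (1E,3S,4R,7Z,12R,13S)-3,4-epoxy-13,19-dihydroxycembra-1,7-diene-9,14-dione | CC(C)/C1=C\[C@@H]2O[C@]2(C)CC/C=C(/CO)C(=O)CC[C@@H](C)[C@H](O)C1=O | target

Total step count: 18. Longest linear sequence: 15 steps (5 to 24, steps 4–18).

**Steps most likely to fail**

Step 16. Three processes could outrun ring closure: hydride delivery to the vinyl oxirane with allylic ring opening, 1,3-elimination of the γ-boryl oxirane, and palladium-induced ionisation of the alkenyl oxirane. The fallback keeps the same bond but uses zinc, so no hydride reagent meets a vinyl oxirane. It sets out from 2 and returns at 23.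
- Compound 2 is hydroborated at the terminal olefin with 9-BBN before any oxirane exists, giving the bis-boryl adduct F1.
- I2/NaOMe converts F1 into (2Z)-5-iodo-3-methylpent-2-en-1-ol F2.
- Sharpless epoxidation with L-(+)-diethyl tartrate gives the iodo epoxy alcohol F3, and Dess–Martin oxidation gives the aldehyde F4.
- Horner–Wadsworth–Emmons union with 19 gives the diiodide F5, and TESOTf/2,6-lutidine gives its C9 triethylsilyl ether F6.
- Zn dust/LiCl in THF inserts only into the primary alkyl iodide to give the alkylzinc iodide F7.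
- Under high dilution with Pd(dppf)Cl2, F7 closes C6–C7 by Negishi coupling to the macrocyclic enone F8.
- Buffered HF·pyridine at 0 °C frees the C9 alcohol F9, and Dess–Martin oxidation gives 23.

Step 15. The crowded α-isopropyl phosphonate anion may add sluggishly, E/Z control may be poor, or the epoxy aldehyde may decay under base. The fallback is an aldol/elimination sequence that also bypasses step 14. It sets out from 18 and returns at 20.
- TESOTf/2,6-lutidine gives the triethylsilyl ether F10.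
- MeNH(OMe)·HCl/i-PrMgCl gives the N-methoxy-N-methylamide F11, and i-BuMgBr gives the isobutyl ketone F12.
- Kinetic enolisation (LDA, −78 °C) at the CH2 side and addition to 4 gives the aldol F13.
- MsCl/Et3N gives the mesylate F14, which DBU eliminates by an E1cB path to the E-enone F15.
- Buffered HF·pyridine removes the triethylsilyl group to give 20.

Step 2. Epoxidation of the Z-olefin may be slow with eroded facial selectivity, and titanium may open the tertiary allylic oxirane. The fallback changes the substrate of the asymmetric step. It sets out from 1 and returns at 3. The enynol 1 is epoxidised directly under the same tartrate control to the ethynyl oxirane F16, whose alkynyl group disfavours ionisation. Semihydrogenation over Pd/CaCO3 poisoned with Pb(OAc)2 then gives 3.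

**Further compounds**
F1 | step 16 | bis(9-BBN) adduct of 2 (C5–B and O–B) | C(/C=C(/C)CCB1C2CCCC1CCC2)OB1C2CCCC1CCC2
F2 | step 16 | (2Z)-5-iodo-3-methylpent-2-en-1-ol | OC/C=C(/C)CCI
F3 | step 16 | [(2S,3R)-3-(2-iodoethyl)-3-methyloxiran-2-yl]methanol | OC[C@@H]1O[C@]1(C)CCI
F4 | step 16 | (2R,3R)-3-(2-iodoethyl)-3-methyloxirane-2-carbaldehyde | O=C[C@@H]1O[C@]1(C)CCI
F5 | step 16 | acyclic C6 alkyl iodide / C7 vinyl iodide enone, C9-OH | I/C=C(/CO[Si](C)(C)C(C)(C)C)C(O)CC[C@@H](C)[C@H](O[Si](C)(C)C(C)(C)C)C(=O)/C(C(C)C)=C/[C@@H]1O[C@]1(C)CCI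
F6 | step 16 | C9 triethylsilyl ether of F5 | I/C=C(/CO[Si](C)(C)C(C)(C)C)C(O[Si](CC)(CC)CC)CC[C@@H](C)[C@H](O[Si](C)(C)C(C)(C)C)C(=O)/C(C(C)C)=C/[C@@H]1O[C@]1(C)CCI
F7 | step 16 | C6 alkylzinc iodide from F6 | I/C=C(/CO[Si](C)(C)C(C)(C)C)C(O[Si](CC)(CC)CC)CC[C@@H](C)[C@H](O[Si](C)(C)C(C)(C)C)C(=O)/C(C(C)C)=C/[C@@H]1O[C@]1(C)CC[Zn]I
F8 | step 16 | macrocyclic 14-enone, C9-OTES | CC(C)/C1=C\[C@@H]2O[C@]2(C)CC/C=C(/CO[Si](C)(C)C(C)(C)C)C(O[Si](CC)(CC)CC)CC[C@@H](C)[C@H](O[Si](C)(C)C(C)(C)C)C1=O
F9 | step 16 | macrocyclic 14-enone, C9-OH | CC(C)/C1=C\[C@@H]2O[C@]2(C)CC/C=C(/CO[Si](C)(C)C(C)(C)C)C(O)CC[C@@H](C)[C@H](O[Si](C)(C)C(C)(C)C)C1=O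
F10 | step 15 | C9 triethylsilyl ether of 18 | I/C=C(/CO[Si](C)(C)C(C)(C)C)C(O[Si](CC)(CC)CC)CC[C@@H](C)[C@H](O[Si](C)(C)C(C)(C)C)C(=O)OC
F11 | step 15 | N-methoxy-N-methylamide from F10 | I/C=C(/CO[Si](C)(C)C(C)(C)C)C(O[Si](CC)(CC)CC)CC[C@@H](C)[C@H](O[Si](C)(C)C(C)(C)C)C(=O)N(C)OC
F12 | step 15 | isobutyl ketone | I/C=C(/CO[Si](C)(C)C(C)(C)C)C(O[Si](CC)(CC)CC)CC[C@@H](C)[C@H](O[Si](C)(C)C(C)(C)C)C(=O)CC(C)C
F13 | step 15 | aldol adduct with 4 (C1 and C2 epimers) | I/C=C(/CO[Si](C)(C)C(C)(C)C)C(O[Si](CC)(CC)CC)CC[C@@H](C)[C@H](O[Si](C)(C)C(C)(C)C)C(=O)C(C(C)C)C(O)[C@@H]1O[C@]1(C)C=C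
F14 | step 15 | C2 mesylate of F13 | I/C=C(/CO[Si](C)(C)C(C)(C)C)C(O[Si](CC)(CC)CC)CC[C@@H](C)[C@H](O[Si](C)(C)C(C)(C)C)C(=O)C(C(C)C)C(OS(C)(=O)=O)[C@@H]1O[C@]1(C)C=C
F15 | step 15 | C9 triethylsilyl ether of 20 | I/C=C(/CO[Si](C)(C)C(C)(C)C)C(O[Si](CC)(CC)CC)CC[C@@H](C)[C@H](O[Si](C)(C)C(C)(C)C)C(=O)/C(C(C)C)=C/[C@@H]1O[C@]1(C)C=C
F16 | step 2 | [(2S,3R)-3-ethynyl-3-methyloxiran-2-yl]methanol | OC[C@@H]1O[C@]1(C)C#C
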